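The lifetime of the pool is the unit to count in here. The pool is starting material plus dormant form, and the south run's first reading, with its remainder counted as dormant form, the resting state, reads as 2.66 parts of it to one part free.

- south: starting material 0.36 M; coupling partner 0.90 M (in portions, 3); second substrate 2.5 M; run made earlier; portions every 30 s
- flask: starting material 0.36 M; coupling partner 0.900 M (in portions, 3); second substrate 1.80 M; time 15 min; the portions of coupling partner follow each other after 30 s, the first at the start

south run (percent of the starting material charged)

| time / min | target / % | starting material / % |
|---|---|---|
| 0.667 | 9.2 | 24.8 |
| 2.00 | 24.7 | 18.7 |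
| 3.00 | 30.1 | 17.5 |
| 5.00 | 35.5 | 16.0 |
| 8.00 | 38.1 | 15.0 |
| 10.0 | 38.0 | 14.7 |
| 12.0 | 38.3 | 14.4 |

(scatter of a reading: 0.3 percentage points)

- concentration of target at 15 min, in M
- concentration of starting material at 15 min, in M
- concentration of coupling partner at 15 min, in M

Two times matter. In the south run, the fall of target rate per free starting material reads as a coupling partner loss rate of 0.410 min⁻¹, so a coupling partner lifetime of 2.44 min. The other time is the pool's lifetime under the whole charge. The first divided by the second is the exposure, a reading from the south plateau with cross product set aside:

exposure = −ln(share of pool not turned into target) = 0.483

The pool lifetime therefore reads as 5.05 min, and this reckoning keeps it for this flask, whose coupling partner charge matches the south run's. This flask holds less second substrate than the south run, so the reckoning lengthens the coupling partner lifetime by a factor 1.19, the middle between no change, if decomposition took the loss, and the full ratio of second substrate, if second substrate took it: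

coupling partner lifetime = 2.91 min
exposure = 0.577
target = 0.158 M

The forecast, holding that “the split is unknown”, gives target 0.151 M (0.14 M to 0.163 M), lower than this reckoning, starting material 0.048 M and coupling partner 0.006 M.

The flask gives target 0.158 M, starting material 0.0475 M and coupling partner 0.00257 M.

    starting material + coupling partner → target (k = 0.0180 L mol⁻¹ s⁻¹)
    second substrate + coupling partner → second product (k = 0.00230 L mol⁻¹ s⁻¹)
    starting material + second substrate → cross product (k = 3.20 × 10⁻⁴ L mol⁻¹ s⁻¹)
    target → over-reaction product (k = 3.20 × 10⁻⁶ s⁻¹)
    coupling partner → decomposed reagent (k = 0.00250 s⁻¹)
    starting material ⇌ dormant form (K = 2.70, k = 0.0640 s⁻¹)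

The flask's target, with cross product set aside, reads back as an exposure of 0.580. The neighbouring flask is like this one but holds 0.22 M of coupling partner, about a quarter of this flask's charge, so the same reckoning scales its exposure to 0.141 and puts its target at 0.0473 M. That neighbouring flask gives 0.0454 M of target, with coupling partner down to 2.48 × 10⁻⁴ M.

The earlier runs and the new flask were generated by integration for substances that don't exist, and the scatter is random.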